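## Structural features

The target 18 is a 2,3-trans flavanonol 3-methyl ether: benzene ring A is fused along C4a–C8a to the dihydropyranone ring C (O1, C2, C3, C4=O), and the aryl ring B is attached at C2. Ring A carries a 5-hydroxyl hydrogen-bonded to the C4 carbonyl, flanked by 6- and 7-methoxyls; ring B is a 2',5'-dihydroxy-4'-methoxyphenyl group, a hydroquinone with one methoxyl. The only stereocentres are the neighbours C2 (R, aryl) and C3 (R, methoxyl), trans on ring C. Fragile points are the C3–H between carbonyl and methoxyl together with the β-aryloxy bond O1–C2 (enolisation and retro-oxa-Michael opening would erase both centres), the benzylic O1–C2 bond that the ortho and para oxygens of ring B make ionisable, and the air-sensitive hydroquinone. The real difficulty is twofold: the C2/C3 pair must be set in absolute terms in a ring that epimerises easily once the ketone is present, and seven oxygen substituents must be told apart (three free hydroxyls against four methyl ethers). The key step uses the fact that O1–C2 and C3–C4 are the two bonds formed when an ortho-quinone methide of ring A (O1=C8a–C4a=C4) adds across a C2=C3 alkene, and that the 2'-hydroxyl of ring B sits beside the alkene carbon C2, where it can hydrogen-bond to a chiral acid. Because an enol ether would place the nucleophilic alkene carbon at the wrong end, the C3 oxygen has to enter as boron and the C4 carbonyl as a methoxyl group.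

## Logic of the disconnections

**18 ⇒ 17.** Cut: the two O–CH2Ph bonds at O2' and O5' and the O–CH3 bond at O5. Reason: the hydroquinone cannot be carried through base, oxidant and acid, and the C5 oxygen is a methyl ether in the cheapest ring A source; the peri carbonyl at C4 is the one handle that distinguishes O5 from O6 and O7. Gain: every phenol is capped and ring A becomes a plain trimethoxy pattern. Demand: one reagent must remove two benzyl groups and exactly one of five methyl groups without opening O1–C2.

**17 ⇒ 16 ⇒ 15.** Cut: no skeletal bond; C4=O is stepped back to C4–OH and then to C4–OCH3. Reason: a C4 methoxyl is what the ring-forming step leaves behind, and as a benzylic ether on the electron-rich ring A it is the only methyl ether that ionises in dilute acid. Gain: the enolisable ketone is absent from all earlier intermediates, so C2 and C3 are configurationally safe until the penultimate step. Demand: water capture of the C4 cation must beat loss of H3, and the oxidation must leave C2–H alone.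

**15 ⇒ 14.** Cut: O3–CH3. Reason: the C3 oxygen arrives as a free hydroxyl. Gain: the methyl group becomes a simple reagent. Demand: no other free hydroxyl may be present, which is why 13 is needed.

**14 ⇒ 13.** Cut: C3–O, replaced by C3–B. Reason: boron is a masked hydroxyl that an alkene can carry without reversing its polarity. Gain: the C3 substituent becomes compatible with the cycloaddition. Demand: oxidation with retention, and a β-methoxy boronate that survives handling.

**13 ⇒ 12.** Cut: O2'–CH2Ph. Reason: the 2'-hydroxyl must be free in the ring-forming step but capped afterwards, so that only O3 is methylated and no phenoxide can expel O1 from C2. Gain: 12 is the direct cycloadduct. Demand: selective phenol alkylation beside the boronate.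

**12 ⇒ 3 + 8 + 9.** Cut: C3–C4 and O1–C2, with the C4 methoxyl traced to 9 (through 10 and 11). Reason: these two bonds are the retron of an oxa-[4+2] addition of a ring A quinone methide to a ring B styrene. Gain: ring C, both stereocentres and full convergence into two arenes of similar size. Demand: regiocontrol (C4 to the boron-bearing carbon), suprafacial addition to the (E)-alkene, facial control by a chiral acid, and ring closure faster than loss of boron.

**8 ⇒ 7 ⇒ 6.** Cut: the C–B bond, then the terminal alkyne carbon. Reason: syn borylmetalation and protonation of a terminal alkyne fixes the (E) geometry, and the alkyne comes from the aldehyde by one-carbon homologation. Gain: a salicylaldehyde. Demand: both steps must tolerate the free phenol.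

**6 ⇒ 4 and 3 ⇒ 1.** Cut: the aryl C–CHO bonds (through 5 and 2). Reason: phenols are formylated ortho under magnesium mediation. Gain: two catalogue phenols. Demand: regiocontrol, which is trivial for 1 (equivalent ortho positions) and in 4 favours the unflanked position para to the methoxyl.

## Other disconnections considered

**Alternative 1:** The cut runs through C2–C3 and the C3–O(methyl) bond, with O1–C2 left for a later ring closure. In the forward direction Rh2(OAc)4 would turn the ring A diazoketone A1 into a rhodium carbene and methanol would add to give an oxonium ylide. A chiral BINOL-derived phosphoric acid would steer the trapping of that ylide by the ring B aldehyde A2, giving the α-methoxy-β-hydroxy ketone A3 with both centres. Loss of the MOM group and closure of O1 onto the benzylic carbon would then lead to 17.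
- In its favour: the C3 methoxyl is installed as such and C4 is a ketone from the start, so no boron, no late methylation and no oxidation-level change at C4 are needed. On step economy this plan is the better one, by roughly two to three steps. Ylide trapping by aldehydes under rhodium/phosphoric acid co-catalysis is an established reaction class, so on precedent it stands at least level with the chosen key step.
- Against it here: A2 carries three alkoxy donors and is a poor electrophile, so the ylide would be expected to collapse by proton shift to the plain O–H insertion product. A1 needs diazomethane-type chemistry on a di-ortho-substituted aroyl group. The C2 centre of A3 is not safely carried into ring C: an SN2 closure would invert it and give the cis series from the (2R,3R) adduct, whereas an SN1 closure erases it and leaves only thermodynamic trans control, with retro-aldol cleavage as a side path.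
- Comparison: the chosen plan forms ring C and both centres in one event; this plan sets the centres on an open chain and must still close the ring without losing them.

**Alternative 2:** Ring B itself is taken apart (C1'–C2', C2'–C3' and C5'–C6'), leaving the ethynylchromanone A4 and the carbene complex Cr(CO)5[C(OMe)C(OMe)=CH2] A5. In the forward direction the alkyne, the alkenylcarbene ligand and one CO would combine in a Dötz benzannulation to the 4-methoxyphenol A6, and (NH4)2Ce(NO3)6 in the same pot would oxidise it to the methoxyquinone A7. Dithionite reduction and 5-O-demethylation would finish the synthesis.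
- In its favour: the 2',5'-dihydroxy/4'-methoxy pattern is differentiated by construction, no benzyl ethers are needed, and the hydroquinone is released by a mild reduction. On this point it is better than the chosen plan, whose last step must cleave two benzyl ethers and one methyl ether at once. Benzannulation of alkenylcarbene complexes with terminal alkynes is well established, so its precedent is firmer than that of step 5.
- Against it: the key step creates no stereocentre, so the whole stereochemical problem moves into A4. A4 is a β-aryloxy ketone with an acidic C3–H that would have to be made enantiopure and then survive warming with a chromium reagent and an oxidant. (NH4)2Ce(NO3)6 could also attack ring A, whose 6-methoxyl stands para to O1. A stoichiometric chromium carbonyl reagent is a toxicity and waste burden.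
- Comparison: it should be longer than the chosen route, because A4 needs an asymmetric synthesis of its own and the 5-methyl ether must still be removed.

**Alternative 3:** The cut removes ring A (C8–C8a and C4a–C5). It leaves the stannylated dihydropyran A8, which already holds ring C, ring B and both centres, and 4-chloro-2,3-dimethoxycyclobut-2-enone A9. In the forward direction Pd2(dba)3 with tri(2-furyl)phosphine would join the two in a Stille coupling. On warming, the coupled cyclobutenone would undergo 4π opening, 6π closure and tautomerisation to the chromanol A10.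
- In its favour: the 5-hydroxyl appears free and the 6- and 7-methoxyls fall into place with no regiochemical question. The selective demethylation of step 11 would not be needed and the end game could be a plain hydrogenolysis, which is a real advantage over the chosen plan. The coupling/electrocyclisation cascade is known chemistry, which step 5 is not.
- Against it: ring A is the cheap part of the molecule (one step from 1), so the key step is spent on the wrong ring. A8 needs an enantioselective dihydropyran synthesis, two oxygenations, lithiation at C6 next to benzyl ethers and a tin reagent. The stereocentres are again made outside the key step, and C4 must still be desilylated and oxidised.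
- Comparison: it should be clearly longer than the chosen route; mechanistically it trades one uncertain asymmetric step for a long, mostly known sequence.

Key step: step 5

Remark 1: in 12 and 13 the boron at C3 ranks C3 below C1', so these compounds are (2S,3S) by the CIP rules although the spatial arrangement is that of (2R,3R) in 18; a 2R label for them would be wrong.
Remark 2: the sense of induction of the phosphoric acid cannot be assigned in advance; the (R)-acid is written, and its antipode is to be used if it favours the wrong C2 series.
Remark 3: phenol 4 (methoxyhydroquinone benzylated at the hydroxyl next to the methoxyl) is taken as a catalogue compound.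

## Route

Step 1
Reactants: 1 3,4,5-trimethoxyphenol
Product: 3 2-hydroxy-4,5,6-trimethoxybenzaldehyde, via salicyl alcohol 2 (not isolated)
Conditions: MgCl2, Et3N, (CH2O)n, MeCN, reflux; then 1 M HCl
Reagents that add atoms: formaldehyde (from paraformaldehyde), C=O
Why: Magnesium-mediated ortho-formylation of a phenol (Casnati–Skattebøl reaction): the magnesium phenoxide delivers formaldehyde to the ortho carbon and the benzylic alkoxide of 2 is oxidised by a second formaldehyde through hydride transfer; the two ortho positions of 1 are equivalent, so only one aldehyde can form.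

Step 2
Reactants: 4 4-(benzyloxy)-3-methoxyphenol
Product: 6 5-(benzyloxy)-2-hydroxy-4-methoxybenzaldehyde, via salicyl alcohol 5 (not isolated)
Conditions: MgCl2, Et3N, (CH2O)n, MeCN, reflux; then 1 M HCl
Reagents that add atoms: formaldehyde (from paraformaldehyde), C=O
Why: The same magnesium-mediated ortho-formylation; of the two ortho positions of 4 the unflanked one para to the methoxyl should react, since the other lies between hydroxyl and methoxyl.

Step 3
Reactants: 6 5-(benzyloxy)-2-hydroxy-4-methoxybenzaldehyde
Product: 7 4-(benzyloxy)-2-ethynyl-5-methoxyphenol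
Conditions: dimethyl (1-diazo-2-oxopropyl)phosphonate, K2CO3 (excess), MeOH, 0 °C → rt
Reagents that add atoms: dimethyl (1-diazo-2-oxopropyl)phosphonate, CC(=O)C(=[N+]=[N-])P(=O)(OC)OC
Why: Seyferth–Gilbert homologation in the Ohira–Bestmann variant: methanolysis of the reagent gives the diazomethylphosphonate anion, which converts the aldehyde into the terminal alkyne by olefination, loss of N2 and 1,2-hydrogen shift; phenolic aldehydes are accepted when the base is in excess.

Step 4
Reactants: 7 4-(benzyloxy)-2-ethynyl-5-methoxyphenol
Product: 8 4-(benzyloxy)-5-methoxy-2-[(E)-2-(4,4,5,5-tetramethyl-1,3,2-dioxaborolan-2-yl)ethenyl]phenol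
Conditions: B2pin2, CuCl (5 mol %), Xantphos (5 mol %), NaOtBu (10 mol %), MeOH, THF, rt
Reagents that add atoms: bis(pinacolato)diboron, CC1(C)OB(OC1(C)C)B1OC(C)(C)C(C)(C)O1
Why: Copper-catalysed formal hydroboration of a terminal aryl alkyne: syn addition of Cu–Bpin places boron on the terminal carbon and protonation of the alkenylcopper by methanol with retention gives the (E)-alkenylboronate; a protic medium is part of the method, so the free phenol should do no harm.

Step 5
Reactants: 3 2-hydroxy-4,5,6-trimethoxybenzaldehyde; 8 4-(benzyloxy)-5-methoxy-2-[(E)-2-(4,4,5,5-tetramethyl-1,3,2-dioxaborolan-2-yl)ethenyl]phenol; 9 trimethyl orthoformate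
Product: 12 4-(benzyloxy)-5-methoxy-2-[(2S,3S)-4,5,6,7-tetramethoxy-3-(4,4,5,5-tetramethyl-1,3,2-dioxaborolan-2-yl)-3,4-dihydro-2H-chromen-2-yl]phenol (2,3-trans; both C4 epimers), via acetal 10 (not isolated), via quinone methide 11 (not isolated)
Conditions: (R)-3,3'-bis(2,4,6-triisopropylphenyl)-1,1'-binaphthyl-2,2'-diyl hydrogen phosphate (10 mol %), 4 Å MS, toluene, 0 °C → rt
Reagents that add atoms: none
Why: Proposed new method: the acid converts 3 and 9 into acetal 10 and ionises it to the 4-methoxy ortho-quinone methide 11, a phenol-stabilised oxocarbenium ion held by the chiral phosphate; its methine carbon is attacked by the boron-bearing alkene carbon of 8, and the resulting benzylic cation, stabilised by the ortho hydroxyl, the para methoxyl and the β C–B bond, is captured by the quinone methide oxygen. The closest known reaction types are the chiral phosphoric acid-catalysed [4+2] addition of ortho-quinone methides to 2-hydroxystyrenes and the acid-catalysed chroman synthesis from salicylaldehydes, orthoformates and styrenes; an alkenylboronate as the 2π partner is without precedent. Ring C closes by an asynchronous inverse-electron-demand oxa-[4+2] addition, the C3–C4 bond leading and the O1–C2 bond closing the six-membered ring on the benzylic cation. C2 is controlled by the phosphate, which bridges 11 and the free 2-hydroxyl of 8 and so selects one alkene face; C3 follows from C2 because the addition is suprafacial on the (E)-alkene, which places aryl and boryl trans; C4 is not controlled and is removed later. The step needs regioselectivity (C4 to the boron-bearing carbon, O1 to the benzylic carbon), which the ring B donors secure by polarising the alkene. It also needs ring closure to outrun loss of boron from the β-boryl cation, which the proximity of O1 in the ion pair and the low Lewis acidity of the pinacol ester should favour.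

Step 6
Reactants: 12 4-(benzyloxy)-5-methoxy-2-[(2S,3S)-4,5,6,7-tetramethoxy-3-(4,4,5,5-tetramethyl-1,3,2-dioxaborolan-2-yl)-3,4-dihydro-2H-chromen-2-yl]phenol
Product: 13 2-{(2S,3S)-2-[2,5-bis(benzyloxy)-4-methoxyphenyl]-4,5,6,7-tetramethoxy-3,4-dihydro-2H-chromen-3-yl}-4,4,5,5-tetramethyl-1,3,2-dioxaborolane (2,3-trans; C4 epimers)
Conditions: BnBr, K2CO3, DMF, rt
Reagents that add atoms: benzyl bromide, BrCc1ccccc1
Why: Williamson etherification of the only acidic hydroxyl; K2CO3 is too weak to affect the alkyl pinacol boronate, and capping the phenol removes the phenoxide that could open O1–C2.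

Step 7
Reactants: 13 2-{(2S,3S)-2-[2,5-bis(benzyloxy)-4-methoxyphenyl]-4,5,6,7-tetramethoxy-3,4-dihydro-2H-chromen-3-yl}-4,4,5,5-tetramethyl-1,3,2-dioxaborolane
Product: 14 (2R,3S)-2-[2,5-bis(benzyloxy)-4-methoxyphenyl]-4,5,6,7-tetramethoxy-3,4-dihydro-2H-chromen-3-ol (2,3-trans; C4 epimers)
Conditions: NaBO3·4H2O, THF/H2O, rt
Reagents that add atoms: sodium perborate, [Na+].[Na+].O[B-]1(O)OO[B-](O)(O)OO1
Why: Oxidation of a secondary alkylboronic ester: hydroperoxide adds to boron and C3 migrates from boron to oxygen with retention, so the trans relation of C2 and C3 is kept (the descriptors change only because the ranking changes).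

Step 8
Reactants: 14 (2R,3S)-2-[2,5-bis(benzyloxy)-4-methoxyphenyl]-4,5,6,7-tetramethoxy-3,4-dihydro-2H-chromen-3-ol
Product: 15 (2R,3S)-2-[2,5-bis(benzyloxy)-4-methoxyphenyl]-3,4,5,6,7-pentamethoxy-3,4-dihydro-2H-chromene (2,3-trans; C4 epimers)
Conditions: NaH, MeI, THF, 0 °C → rt
Reagents that add atoms: iodomethane, CI
Why: Williamson methylation of the only free hydroxyl; the substrate has no carbonyl and no acidic C–H at this stage, so a strong base is safe.

Step 9
Reactants: 15 (2R,3S)-2-[2,5-bis(benzyloxy)-4-methoxyphenyl]-3,4,5,6,7-pentamethoxy-3,4-dihydro-2H-chromene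
Product: 16 (2R,3S)-2-[2,5-bis(benzyloxy)-4-methoxyphenyl]-3,5,6,7-tetramethoxy-3,4-dihydro-2H-chromen-4-ol (2,3-trans; C4 epimers)
Conditions: TsOH·H2O (10 mol %), THF/H2O 4:1, rt
Reagents that add atoms: water, O
Why: SN1 hydrolysis of a benzylic methyl ether: only C4 ionises in dilute acid, because its cation is stabilised by O1 and the 5- and 7-methoxyls of ring A, while the C3 methoxyl cannot ionise; excess water traps the cation and the C4 configuration is irrelevant.

Step 10
Reactants: 16 (2R,3S)-2-[2,5-bis(benzyloxy)-4-methoxyphenyl]-3,5,6,7-tetramethoxy-3,4-dihydro-2H-chromen-4-ol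
Product: 17 (2R,3R)-2-[2,5-bis(benzyloxy)-4-methoxyphenyl]-3,5,6,7-tetramethoxy-2,3-dihydro-4H-chromen-4-one
Conditions: Dess–Martin periodinane, pyridine, CH2Cl2, 0 °C → rt
Reagents that add atoms: none
Why: Dess–Martin oxidation of the secondary benzylic alcohol to the aryl ketone under buffered conditions that should not epimerise C3; if C3 equilibrated at all, the 2,3-trans isomer is the favoured one.

Step 11
Reactants: 17 (2R,3R)-2-[2,5-bis(benzyloxy)-4-methoxyphenyl]-3,5,6,7-tetramethoxy-2,3-dihydro-4H-chromen-4-one
Product: 18 (2R,3R)-2-(2,5-dihydroxy-4-methoxyphenyl)-5-hydroxy-3,6,7-trimethoxy-2,3-dihydro-4H-chromen-4-one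
Conditions: BCl3, C6HMe5, CH2Cl2, −78 → 0 °C; then MeOH, H2O
Reagents that add atoms: none
Why: BCl3 cleaves aryl benzyl ethers at low temperature with pentamethylbenzene trapping the benzyl cation, and it removes the 5-methyl group selectively because boron sits in a six-membered chelate between the C4 carbonyl and O5 (chelation-controlled demethylation of a peri-methoxy ketone); the other methyl ethers lack this activation.

## Compound list

1 | 3,4,5-trimethoxyphenol | COc1cc(O)cc(OC)c1OC | starting material
2 | 2-(hydroxymethyl)-3,4,5-trimethoxyphenol (as its magnesium salt) | COc1cc(O)c(CO)c(OC)c1OC | intermediate (not isolated)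
3 | 2-hydroxy-4,5,6-trimethoxybenzaldehyde | COc1cc(O)c(C=O)c(OC)c1OC | intermediate
4 | 4-(benzyloxy)-3-methoxyphenol | COc1cc(O)ccc1OCc1ccccc1 | starting material
5 | 4-(benzyloxy)-2-(hydroxymethyl)-5-methoxyphenol (as its magnesium salt) | COc1cc(O)c(CO)cc1OCc1ccccc1 | intermediate (not isolated)
6 | 5-(benzyloxy)-2-hydroxy-4-methoxybenzaldehyde | COc1cc(O)c(C=O)cc1OCc1ccccc1 | intermediate
7 | 4-(benzyloxy)-2-ethynyl-5-methoxyphenol | COc1cc(O)c(C#C)cc1OCc1ccccc1 | intermediate
8 | 4-(benzyloxy)-5-methoxy-2-[(E)-2-(4,4,5,5-tetramethyl-1,3,2-dioxaborolan-2-yl)ethenyl]phenol | CC1(C)OB(/C=C/c2cc(OCc3ccccc3)c(OC)cc2O)OC1(C)C | intermediate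
9 | trimethyl orthoformate | COC(OC)OC | starting material
10 | 2-(dimethoxymethyl)-3,4,5-trimethoxyphenol | COc1cc(O)c(C(OC)OC)c(OC)c1OC | intermediate (not isolated)
11 | 3,4,5-trimethoxy-6-(methoxymethylidene)cyclohexa-2,4-dien-1-one (4-methoxy ortho-quinone methide) | COC=C1C(=O)C=C(OC)C(OC)=C1OC | intermediate (not isolated)
12 | 4-(benzyloxy)-5-methoxy-2-[(2S,3S)-4,5,6,7-tetramethoxy-3-(4,4,5,5-tetramethyl-1,3,2-dioxaborolan-2-yl)-3,4-dihydro-2H-chromen-2-yl]phenol, 2,3-trans, C4 epimers | COc1cc(O)c([C@H]2Oc3cc(OC)c(OC)c(OC)c3C(OC)[C@@H]2B2OC(C)(C)C(C)(C)O2)cc1OCc1ccccc1 | intermediate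
13 | 2-{(2S,3S)-2-[2,5-bis(benzyloxy)-4-methoxyphenyl]-4,5,6,7-tetramethoxy-3,4-dihydro-2H-chromen-3-yl}-4,4,5,5-tetramethyl-1,3,2-dioxaborolane, 2,3-trans, C4 epimers | COc1cc(OCc4ccccc4)c([C@H]2Oc3cc(OC)c(OC)c(OC)c3C(OC)[C@@H]2B2OC(C)(C)C(C)(C)O2)cc1OCc1ccccc1 | intermediate
14 | (2R,3S)-2-[2,5-bis(benzyloxy)-4-methoxyphenyl]-4,5,6,7-tetramethoxy-3,4-dihydro-2H-chromen-3-ol, 2,3-trans, C4 epimers | COc1cc(OCc4ccccc4)c([C@H]2Oc3cc(OC)c(OC)c(OC)c3C(OC)[C@@H]2O)cc1OCc1ccccc1 | intermediate
15 | (2R,3S)-2-[2,5-bis(benzyloxy)-4-methoxyphenyl]-3,4,5,6,7-pentamethoxy-3,4-dihydro-2H-chromene, 2,3-trans, C4 epimers | COc1cc(OCc4ccccc4)c([C@H]2Oc3cc(OC)c(OC)c(OC)c3C(OC)[C@@H]2OC)cc1OCc1ccccc1 | intermediate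
16 | (2R,3S)-2-[2,5-bis(benzyloxy)-4-methoxyphenyl]-3,5,6,7-tetramethoxy-3,4-dihydro-2H-chromen-4-ol, 2,3-trans, C4 epimers | COc1cc(OCc4ccccc4)c([C@H]2Oc3cc(OC)c(OC)c(OC)c3C(O)[C@@H]2OC)cc1OCc1ccccc1 | intermediate
17 | (2R,3R)-2-[2,5-bis(benzyloxy)-4-methoxyphenyl]-3,5,6,7-tetramethoxy-2,3-dihydro-4H-chromen-4-one | COc1cc(OCc4ccccc4)c([C@H]2Oc3cc(OC)c(OC)c(OC)c3C(=O)[C@@H]2OC)cc1OCc1ccccc1 | intermediate
18 | (2R,3R)-2-(2,5-dihydroxy-4-methoxyphenyl)-5-hydroxy-3,6,7-trimethoxy-2,3-dihydro-4H-chromen-4-one | COc1cc(O)c([C@H]2Oc3cc(OC)c(OC)c(O)c3C(=O)[C@@H]2OC)cc1O | target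

## Step count and least certain steps

Total: 11 steps. Longest linear sequence: 10 steps (from 4 through steps 2 to 11); ring A aldehyde 3 joins after one step.

**Step 5 (key step).**
- What may go wrong: the β-boryl benzylic cation may lose boron before O1 closes (ipso substitution of the alkenylboronate), or the product may re-ionise at C4 under the acid and undergo deborylative elimination to the 2H-chromene. Facial selectivity may also be poor.
- Why: β-boryl cations and β-methoxy boronates are both set up for elimination, and the boronate oxygens and liberated methanol compete with the 2-hydroxyl for the phosphate.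
- Fallback (known chemistry, from 1 and 6, rejoining at 17): 1 is acetylated ortho to the hydroxyl (AcOH, BF3·OEt2, Friedel–Crafts conditions) to 1-(2-hydroxy-4,5,6-trimethoxyphenyl)ethan-1-one F1 and protected (MOMCl, iPr2NEt) as 1-[2-(methoxymethoxy)-4,5,6-trimethoxyphenyl]ethan-1-one F2. 6 is benzylated (BnBr, K2CO3) to 2,5-bis(benzyloxy)-4-methoxybenzaldehyde F3. Claisen–Schmidt condensation of F2 with F3 (KOH, EtOH) gives (E)-3-[2,5-bis(benzyloxy)-4-methoxyphenyl]-1-[2-(methoxymethoxy)-4,5,6-trimethoxyphenyl]prop-2-en-1-one F4. Juliá–Colonna epoxidation (poly-L-leucine, urea–H2O2, DBU, THF) should give {(2R,3S)-3-[2,5-bis(benzyloxy)-4-methoxyphenyl]oxiran-2-yl}[2-(methoxymethoxy)-4,5,6-trimethoxyphenyl]methanone F5. HCl in methanol removes the MOM group and the freed phenol opens the epoxide at the benzylic carbon to (2R,3R)-2-[2,5-bis(benzyloxy)-4-methoxyphenyl]-3-hydroxy-5,6,7-trimethoxy-2,3-dihydro-4H-chromen-4-one F6, trans by inversion or by equilibration through the benzylic cation. MeI with Ag2O then methylates the 3-hydroxyl to 17.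

**Step 4.**
- What may go wrong: cyclisation of the ortho-ethynylphenol onto the alkyne (benzofuran formation) under copper and base, and sequestration of copper by the phenoxide leading to stalled borylation. The preceding homologation of a phenoxide-deactivated aldehyde may also be sluggish.
- Fallback (from 6, rejoining at 8, bypassing steps 3 and 4): 6 is silylated (TBSCl, imidazole, DMF) to 5-(benzyloxy)-2-[(tert-butyldimethylsilyl)oxy]-4-methoxybenzaldehyde F7. A boron-Wittig reaction with CH2(Bpin)2 and lithium 2,2,6,6-tetramethylpiperidide (THF, −78 °C → rt) gives tert-butyl{4-(benzyloxy)-5-methoxy-2-[(E)-2-(4,4,5,5-tetramethyl-1,3,2-dioxaborolan-2-yl)ethenyl]phenoxy}dimethylsilane F8. K2CO3 in methanol cleaves the aryl silyl ether to 8.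

**Step 9.**
- What may go wrong: loss of H3 from the C4 cation (elimination to the enol ether and on to a 3-ketone) competing with capture by water, and slower ionisation of O1–C2 epimerising C2.
- Why: H3 is axial and aligned with the cation, and ring B makes C2 a second benzylic ether.
- Fallback (from 15, rejoining at 17): direct oxidation of the benzylic methyl ether with DDQ in wet CH2Cl2, where hydride abstraction at C4 gives the methoxy-oxocarbenium ion and water releases the ketone. No new compound is made (F0), and the acid-mediated step is avoided altogether.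

**Step 11.**
- What may go wrong: over-demethylation (the 3-methoxyl through a five-membered chelate, or the 6-methoxyl next to the new O5–B bond), Friedel–Crafts benzylation of the electron-rich ring B, and Lewis-acid opening of O1–C2.
- Fallback (from 17, rejoining at 18): hydrogenolysis (H2, 10 % Pd on carbon, EtOAc/MeOH) removes both benzyl groups to give (2R,3R)-2-(2,5-dihydroxy-4-methoxyphenyl)-3,5,6,7-tetramethoxy-2,3-dihydro-4H-chromen-4-one F9. MgI2·OEt2 (toluene/ether, mild warming) then demethylates only the chelated 5-methoxyl to give 18.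

## Further compounds

F1 | step 5 | 1-(2-hydroxy-4,5,6-trimethoxyphenyl)ethan-1-one | COc1cc(O)c(C(C)=O)c(OC)c1OC
F2 | step 5 | 1-[2-(methoxymethoxy)-4,5,6-trimethoxyphenyl]ethan-1-one | COCOc1cc(OC)c(OC)c(OC)c1C(C)=O
F3 | step 5 | 2,5-bis(benzyloxy)-4-methoxybenzaldehyde | COc1cc(OCc2ccccc2)c(C=O)cc1OCc1ccccc1
F4 | step 5 | (E)-3-[2,5-bis(benzyloxy)-4-methoxyphenyl]-1-[2-(methoxymethoxy)-4,5,6-trimethoxyphenyl]prop-2-en-1-one | COCOc1cc(OC)c(OC)c(OC)c1C(=O)/C=C/c1cc(OCc2ccccc2)c(OC)cc1OCc1ccccc1
F5 | step 5 | {(2R,3S)-3-[2,5-bis(benzyloxy)-4-methoxyphenyl]oxiran-2-yl}[2-(methoxymethoxy)-4,5,6-trimethoxyphenyl]methanone | COCOc1cc(OC)c(OC)c(OC)c1C(=O)[C@@H]1O[C@H]1c1cc(OCc2ccccc2)c(OC)cc1OCc1ccccc1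
F6 | step 5 | (2R,3R)-2-[2,5-bis(benzyloxy)-4-methoxyphenyl]-3-hydroxy-5,6,7-trimethoxy-2,3-dihydro-4H-chromen-4-one | COc1cc(OCc4ccccc4)c([C@H]2Oc3cc(OC)c(OC)c(OC)c3C(=O)[C@@H]2O)cc1OCc1ccccc1
F7 | step 4 | 5-(benzyloxy)-2-[(tert-butyldimethylsilyl)oxy]-4-methoxybenzaldehyde | COc1cc(O[Si](C)(C)C(C)(C)C)c(C=O)cc1OCc1ccccc1
F8 | step 4 | tert-butyl{4-(benzyloxy)-5-methoxy-2-[(E)-2-(4,4,5,5-tetramethyl-1,3,2-dioxaborolan-2-yl)ethenyl]phenoxy}dimethylsilane | CC1(C)OB(/C=C/c2cc(OCc3ccccc3)c(OC)cc2O[Si](C)(C)C(C)(C)C)OC1(C)C
F0 | step 9 | none | none
F9 | step 11 | (2R,3R)-2-(2,5-dihydroxy-4-methoxyphenyl)-3,5,6,7-tetramethoxy-2,3-dihydro-4H-chromen-4-one | COc1cc(O)c([C@H]2Oc3cc(OC)c(OC)c(OC)c3C(=O)[C@@H]2OC)cc1O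
A1 | alternative 1 | 2-diazo-1-[2-(methoxymethoxy)-4,5,6-trimethoxyphenyl]ethan-1-one | COCOc1cc(OC)c(OC)c(OC)c1C(=O)C=[N+]=[N-]
A2 | alternative 1 | 2,5-bis(benzyloxy)-4-methoxybenzaldehyde | COc1cc(OCc2ccccc2)c(C=O)cc1OCc1ccccc1
A3 | alternative 1 | (2R,3R)-3-[2,5-bis(benzyloxy)-4-methoxyphenyl]-3-hydroxy-2-methoxy-1-[2-(methoxymethoxy)-4,5,6-trimethoxyphenyl]propan-1-one | COCOc1cc(OC)c(OC)c(OC)c1C(=O)[C@H](OC)[C@H](O)c1cc(OCc2ccccc2)c(OC)cc1OCc1ccccc1
A4 | alternative 2 | (2R,3R)-2-ethynyl-3,5,6,7-tetramethoxy-2,3-dihydro-4H-chromen-4-one | C#C[C@H]1Oc2cc(OC)c(OC)c(OC)c2C(=O)[C@@H]1OC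
A5 | alternative 2 | pentacarbonyl[methoxy(1-methoxyethenyl)carbene]chromium, Cr(CO)5[C(OMe)C(OMe)=CH2] | COC(=C)C(OC)=[Cr](=C=O)(=C=O)(=C=O)(=C=O)=C=O
A6 | alternative 2 | (2R,3R)-2-(2-hydroxy-4,5-dimethoxyphenyl)-3,5,6,7-tetramethoxy-2,3-dihydro-4H-chromen-4-one | COc1cc(O)c([C@H]2Oc3cc(OC)c(OC)c(OC)c3C(=O)[C@@H]2OC)cc1OC
A7 | alternative 2 | (2R,3R)-3,5,6,7-tetramethoxy-2-(4-methoxy-3,6-dioxocyclohexa-1,4-dien-1-yl)-2,3-dihydro-4H-chromen-4-one | COC1=CC(=O)C(=CC1=O)[C@H]1Oc2cc(OC)c(OC)c(OC)c2C(=O)[C@@H]1OC
A8 | alternative 3 | tributyl{(2R,3R)-2-[2,5-bis(benzyloxy)-4-methoxyphenyl]-4-[(tert-butyldimethylsilyl)oxy]-3-methoxy-3,4-dihydro-2H-pyran-6-yl}stannane, 2,3-trans, either C4 epimer | COc1cc(OCc4ccccc4)c([C@H]2OC(=CC(O[Si](C)(C)C(C)(C)C)[C@@H]2OC)[Sn](CCCC)(CCCC)CCCC)cc1OCc1ccccc1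
A9 | alternative 3 | 4-chloro-2,3-dimethoxycyclobut-2-en-1-one | COC1=C(OC)C(Cl)C1=O
A10 | alternative 3 | (2R,3R)-2-[2,5-bis(benzyloxy)-4-methoxyphenyl]-4-[(tert-butyldimethylsilyl)oxy]-3,6,7-trimethoxy-3,4-dihydro-2H-chromen-5-ol, 2,3-trans, either C4 epimer | COc1cc(OCc4ccccc4)c([C@H]2Oc3cc(OC)c(OC)c(O)c3C(O[Si](C)(C)C(C)(C)C)[C@@H]2OC)cc1OCc1ccccc1
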